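**Retrosynthetic overview**
1. Target 13 ⇐ ester 11 by ozonolysis: the cyclohexene ring of dihydro-β-ionone is carried as a masked 1,6-diketone and opened last.
2. 1,2-Dioxane of 11 ⇐ trans-β-lactone 8: the C3–O bond is made by 6-exo SN2 opening of the lactone by the C6 peroxide (inversion at C3; C2 comes with the lactone).
3. 8 ⇐ aldehyde 7 + methylketene (catalytic asymmetric trans-selective [2+2]).
4. 7 ⇐ epoxide 2 ⇐ ketone 1: the C6–O bond is made by invertive perhydrolysis of the (S)-epoxide; two carbons are added by Swern–Wittig and conjugate reduction.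
5. Rings in order: oxirane (made step 1, opened step 2), oxetan-2-one (made step 6, opened step 7), 1,2-dioxane (step 7); cyclohexene cleaved in step 8.

Assumption: dihydro-β-ionone (a fragrance chemical, also one step from β-ionone) counts as a cheap commercial starting material; all other carbons come from commodity reagents.
Assumption: the enantiomer named for each chiral catalyst is the one that gives the configuration drawn; if the sense of induction is the other one, the mirror-image catalyst is used.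

**Route**

Step 1
Reactants: 1 dihydro-β-ionone [4-(2,6,6-trimethylcyclohex-1-en-1-yl)butan-2-one]
Product: 2 (S)-2-methyl-2-[2-(2,6,6-trimethylcyclohex-1-en-1-yl)ethyl]oxirane
Conditions: Me3S(O)I, NaH (ylide, 1.2 equiv); (S)-LaLi3(binaphthoxide)3 5 mol%, (2,4,6-(MeO)3C6H2)3P=O 5 mol%, 5 Å MS, THF, rt
Reagents that add atoms: trimethylsulfoxonium iodide, C[S+](C)(C)=O.[I-]
Why: Catalytic asymmetric Corey–Chaykovsky epoxidation, in which the La/Li binaphthoxide activates the methyl ketone and the sulfoxonium ylide in one chiral pocket and tells CH3 from the CH2CH2R chain (alkyl methyl ketones typically give above 90% ee), so that C6 of the target is set as the quaternary oxirane carbon while the hindered ring alkene is inert to the ylide.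

Step 2
Reactants: 2 (S)-2-methyl-2-[2-(2,6,6-trimethylcyclohex-1-en-1-yl)ethyl]oxirane
Product: 3 (R)-2-hydroperoxy-2-methyl-4-(2,6,6-trimethylcyclohex-1-en-1-yl)butan-1-ol
Conditions: H2O2 (anhydrous, in Et2O, 6 equiv), H3PMo12O40 (3 mol%), Et2O, 0 °C to rt
Reagents that add atoms: hydrogen peroxide, OO
Why: Heteropolyacid-catalysed perhydrolysis of a 2,2-disubstituted epoxide, in which H2O2 attacks the activated oxirane at the tertiary carbon from the rear (SN2-like, inversion), so the C6–O bond of the future peroxide is formed with clean turnover of the centre fixed in step 1, and the very hindered ring alkene is not epoxidised in ether at room temperature.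

Step 3
Reactants: 3 (R)-2-hydroperoxy-2-methyl-4-(2,6,6-trimethylcyclohex-1-en-1-yl)butan-1-ol
Product: 4 triethyl{[(2R)-2-methyl-1-(triethylsilyloxy)-4-(2,6,6-trimethylcyclohex-1-en-1-yl)butan-2-yl]peroxy}silane
Conditions: Et3SiCl (2.4 equiv), imidazole, DMF, 0 °C
Reagents that add atoms: chlorotriethylsilane, CC[Si](Cl)(CC)CC
Why: Standard silylation with a silyl chloride and imidazole caps both O–H groups, the tertiary triethylsilyl peroxide being the usual robust protected form of a hydroperoxide, and no stereocentre is touched.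

Step 4
Reactants: 4 triethyl{[(2R)-2-methyl-1-(triethylsilyloxy)-4-(2,6,6-trimethylcyclohex-1-en-1-yl)butan-2-yl]peroxy}silane
Product: 6 (2E,4R)-4-methyl-4-[(triethylsilyl)peroxy]-6-(2,6,6-trimethylcyclohex-1-en-1-yl)hex-2-enal, via silylperoxy aldehyde 5 (not isolated)
Conditions: (COCl)2, DMSO, CH2Cl2, −78 to −40 °C; Et3N, to 0 °C; then Ph3P=CHCHO, rt to 40 °C
Reagents that add atoms: (triphenylphosphoranylidene)acetaldehyde, O=CC=P(c1ccccc1)(c1ccccc1)c1ccccc1
Why: Swern conditions convert a primary triethylsilyl ether directly into the aldehyde (the hindered tertiary silyl peroxide is not activated), and the non-enolisable α-peroxy aldehyde is trapped in the same flask by Wittig olefination with the stabilised formyl ylide, which gives the E-enal.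

Step 5
Reactants: 6 (2E,4R)-4-methyl-4-[(triethylsilyl)peroxy]-6-(2,6,6-trimethylcyclohex-1-en-1-yl)hex-2-enal
Product: 7 (4R)-4-methyl-4-[(triethylsilyl)peroxy]-6-(2,6,6-trimethylcyclohex-1-en-1-yl)hexanal
Conditions: Hantzsch ester (1.2 equiv), Bn2NH2+ CF3CO2− (10 mol%), THF, rt to 40 °C
Reagents that add atoms: none
Why: Iminium-catalysed transfer hydrogenation with a Hantzsch ester reduces only the conjugated C=C (hydride to C5; there is no γ-hydrogen, so no dienamine and no loss of the peroxide), a metal-free conjugate reduction that leaves the O–O bond, the ring alkene and C6 untouched.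

Step 6
Reactants: 7 (4R)-4-methyl-4-[(triethylsilyl)peroxy]-6-(2,6,6-trimethylcyclohex-1-en-1-yl)hexanal
Product: 8 (3R,4R)-3-methyl-4-{(3R)-3-methyl-3-[(triethylsilyl)peroxy]-5-(2,6,6-trimethylcyclohex-1-en-1-yl)pentyl}oxetan-2-one (trans-β-lactone)
Conditions: EtCOBr (3 equiv), iPr2NEt (2.5 equiv), [AlCl(L)]Br2 (10 mol%; L = (S,S)-cyclohexane-1,2-diamine salen ligand with 3,3′-bis(pyridinium-1-ylmethyl) and 5,5′-di-tert-butyl groups), CH2Cl2, −70 °C
Reagents that add atoms: propionyl bromide, CCC(=O)Br
Why: Catalytic asymmetric ketene–aldehyde [2+2] cyclocondensation in its trans-selective variant, in which the chiral aluminium salen Lewis acid binds the aldehyde while its pyridinium bromide arms deliver the acyl bromide enolate of in situ methylketene to one aldehyde face, so C2 and C3 are set together as the trans-(3R,4R)-β-lactone under catalyst control (the remote C6 centre has no influence).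

Step 7
Reactants: 8 (3R,4R)-3-methyl-4-{(3R)-3-methyl-3-[(triethylsilyl)peroxy]-5-(2,6,6-trimethylcyclohex-1-en-1-yl)pentyl}oxetan-2-one
Product: 11 methyl (2R)-2-{(3S,6R)-6-methyl-6-[2-(2,6,6-trimethylcyclohex-1-en-1-yl)ethyl]-1,2-dioxan-3-yl}propanoate, via lactone hydroperoxide 9 (not isolated), via dioxane acid 10 (not isolated)
Conditions: Bu4NF (1.05 equiv), THF (0.01 M), −20 to 0 °C; then MeI (3 equiv), 0 °C to rt
Reagents that add atoms: iodomethane, CI
Why: Proposed new method: fluoride removes the silyl group to give the tertiary peroxide anion, an α-effect nucleophile held five atoms from lactone C4, which opens the strained β-lactone by 6-exo-tet SN2 alkyl–oxygen cleavage with inversion at C3 (carboxylate leaving group, about 23 kcal/mol of ring strain released, whereas acyl attack would need an eight-membered perester and enolisation of a β-lactone is far too slow for this weak base), thereby closing the 1,2-dioxane, forming the C3–O bond and setting C3 before the carboxylate is O-methylated in the same flask; the closest known reactions are the SN2 C4-opening of β-lactones by azide, thiolate and carboxylate nucleophiles with inversion and the desilylation-triggered 6-exo cyclisation of silyl peroxides onto epoxides or alkyl sulfonates (intramolecular hydroperoxide alkylation).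

Step 8
Reactants: 11 methyl (2R)-2-{(3S,6R)-6-methyl-6-[2-(2,6,6-trimethylcyclohex-1-en-1-yl)ethyl]-1,2-dioxan-3-yl}propanoate
Product: 13 diacarperoxide C [methyl (2R)-2-[(3S,6S)-6-(4,4-dimethyl-3,8-dioxononyl)-6-methyl-1,2-dioxan-3-yl]propanoate], via methoxy hydroperoxide 12 (not isolated)
Conditions: O3, CH2Cl2–MeOH (4:1), −78 °C; then Me2S, −78 °C to rt
Reagents that add atoms: ozone, [O-][O+]=O
Why: Ozonolysis (Criegee cleavage, carbonyl oxide trapped by methanol, the resulting hydroperoxide reduced by Me2S) cuts the only C=C, the tetrasubstituted ring alkene, to the 1,6-diketone, while the dialkyl peroxide, the ester and the three stereocentres are inert to ozone and to Me2S (the C6 descriptor changes from R to S only because the side-chain priority changes).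

**Compound list**
1 | dihydro-β-ionone, 4-(2,6,6-trimethylcyclohex-1-en-1-yl)butan-2-one | CC(=O)CCC1=C(C)CCCC1(C)C | starting material
2 | (S)-2-methyl-2-[2-(2,6,6-trimethylcyclohex-1-en-1-yl)ethyl]oxirane | C[C@]1(CCC2=C(C)CCCC2(C)C)CO1 | intermediate
3 | (R)-2-hydroperoxy-2-methyl-4-(2,6,6-trimethylcyclohex-1-en-1-yl)butan-1-ol | OC[C@@](C)(CCC1=C(C)CCCC1(C)C)OO | intermediate
4 | triethyl{[(2R)-2-methyl-1-(triethylsilyloxy)-4-(2,6,6-trimethylcyclohex-1-en-1-yl)butan-2-yl]peroxy}silane | CC[Si](CC)(CC)OC[C@@](C)(CCC1=C(C)CCCC1(C)C)OO[Si](CC)(CC)CC | intermediate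
5 | (R)-2-methyl-2-[(triethylsilyl)peroxy]-4-(2,6,6-trimethylcyclohex-1-en-1-yl)butanal | O=C[C@@](C)(CCC1=C(C)CCCC1(C)C)OO[Si](CC)(CC)CC | intermediate (not isolated)
6 | (2E,4R)-4-methyl-4-[(triethylsilyl)peroxy]-6-(2,6,6-trimethylcyclohex-1-en-1-yl)hex-2-enal | O=C/C=C/[C@@](C)(CCC1=C(C)CCCC1(C)C)OO[Si](CC)(CC)CC | intermediate
7 | (4R)-4-methyl-4-[(triethylsilyl)peroxy]-6-(2,6,6-trimethylcyclohex-1-en-1-yl)hexanal | O=CCC[C@@](C)(CCC1=C(C)CCCC1(C)C)OO[Si](CC)(CC)CC | intermediate
8 | (3R,4R)-3-methyl-4-{(3R)-3-methyl-3-[(triethylsilyl)peroxy]-5-(2,6,6-trimethylcyclohex-1-en-1-yl)pentyl}oxetan-2-one | C[C@H]1C(=O)O[C@@H]1CC[C@@](C)(CCC2=C(C)CCCC2(C)C)OO[Si](CC)(CC)CC | intermediate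
9 | (3R,4R)-4-[(3R)-3-hydroperoxy-3-methyl-5-(2,6,6-trimethylcyclohex-1-en-1-yl)pentyl]-3-methyloxetan-2-one (present as its Bu4N peroxide salt) | C[C@H]1C(=O)O[C@@H]1CC[C@@](C)(CCC2=C(C)CCCC2(C)C)OO | intermediate (not isolated)
10 | (2R)-2-{(3S,6R)-6-methyl-6-[2-(2,6,6-trimethylcyclohex-1-en-1-yl)ethyl]-1,2-dioxan-3-yl}propanoic acid (present as its Bu4N carboxylate) | OC(=O)[C@H](C)[C@@H]1CC[C@@](C)(CCC2=C(C)CCCC2(C)C)OO1 | intermediate (not isolated)
11 | methyl (2R)-2-{(3S,6R)-6-methyl-6-[2-(2,6,6-trimethylcyclohex-1-en-1-yl)ethyl]-1,2-dioxan-3-yl}propanoate | COC(=O)[C@H](C)[C@@H]1CC[C@@](C)(CCC2=C(C)CCCC2(C)C)OO1 | intermediate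
12 | methyl (2R)-2-[(3S,6S)-6-(8-hydroperoxy-8-methoxy-4,4-dimethyl-3-oxononyl)-6-methyl-1,2-dioxan-3-yl]propanoate (both epimers at the new peroxyketal carbon; drawn as the regioisomer with the peroxyketal at the methyl-bearing carbon, the other regioisomer gives the same product) | COC(=O)[C@H](C)[C@@H]1CC[C@@](C)(CCC(=O)C(C)(C)CCCC(C)(OC)OO)OO1 | intermediate (not isolated)
13 | diacarperoxide C, methyl (2R)-2-[(3S,6S)-6-(4,4-dimethyl-3,8-dioxononyl)-6-methyl-1,2-dioxan-3-yl]propanoate | COC(=O)[C@H](C)[C@@H]1CC[C@@](C)(CCC(=O)C(C)(C)CCCC(C)=O)OO1 | target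

**Step count and risks**
Total steps: 8. Longest linear sequence: 8 (fully linear from 1).

Most likely to fail, in order:

Step 7 (the proposed new ring closure). Risks are attack of fluoride or of the peroxide anion at the lactone carbonyl, intermolecular reaction, and base-induced loss of CO2 or elimination from the lactone. The fallback uses known chemistry, sets out from 7 and comes back at 11, bypassing 8. Wittig olefination of 7 with Ph3P=C(CH3)CO2Me (CH2Cl2, rt) gives methyl (2E,6S)-2,6-dimethyl-6-[(triethylsilyl)peroxy]-8-(2,6,6-trimethylcyclohex-1-en-1-yl)oct-2-enoate F1. HF·pyridine then frees methyl (2E,6S)-6-hydroperoxy-2,6-dimethyl-8-(2,6,6-trimethylcyclohex-1-en-1-yl)oct-2-enoate F2, which undergoes the established base-mediated intramolecular peroxy-Michael addition (Et2NH, CF3CH2OH) to the 1,2-dioxane. C6 is fixed, but C2 and C3 are not controlled in this fallback, so 11 has to be separated from its C2/C3 diastereomers by HPLC.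

Step 6 (trans-selective [2+2] on a functionalised aldehyde with a specialised catalyst). Risks are a low trans:cis ratio or low ee. The fallback sets out from 7 and comes back at 8. Aldehyde 7 is condensed with acetyl chloride (iPr2NEt, LiClO4, O-trimethylsilylquinidine or its quinine pseudo-enantiomer, whichever gives 4R; CH2Cl2–Et2O, −78 °C) to the 3-unsubstituted lactone (4R)-4-{(3R)-3-methyl-3-[(triethylsilyl)peroxy]-5-(2,6,6-trimethylcyclohex-1-en-1-yl)pentyl}oxetan-2-one F3. Its lithium enolate (LiN(SiMe3)2, THF, −78 °C) is methylated with MeI anti to the C4 side chain, which gives the trans-lactone 8.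

Step 2 (perhydrolysis of the epoxide). Risks are epoxidation of the ring alkene by the molybdenum/H2O2 system, rearrangement of the epoxide to an aldehyde, and partial loss of stereospecificity. The fallback sets out from 1 and comes back at 7.
- With the same La/Li catalyst but excess ylide (45 °C), ketone 1 is taken in one pot through the epoxide to (S)-2-methyl-2-[2-(2,6,6-trimethylcyclohex-1-en-1-yl)ethyl]oxetane F4.
- Opening with ethereal H2O2 promoted by Me3SiOSO2CF3 (inversion at the tertiary carbon, a known oxetane reaction) gives (R)-3-hydroperoxy-3-methyl-5-(2,6,6-trimethylcyclohex-1-en-1-yl)pentan-1-ol F5.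
- Et3SiCl/imidazole gives triethyl{[(3R)-3-methyl-1-(triethylsilyloxy)-5-(2,6,6-trimethylcyclohex-1-en-1-yl)pentan-3-yl]peroxy}silane F6.
- Swern oxidation (iPr2NEt, −78 °C) gives (R)-3-methyl-3-[(triethylsilyl)peroxy]-5-(2,6,6-trimethylcyclohex-1-en-1-yl)pentanal F7.
- Wittig reaction with Ph3P=CHOMe gives the enol ether (4R)-1-methoxy-4-methyl-4-[(triethylsilyl)peroxy]-6-(2,6,6-trimethylcyclohex-1-en-1-yl)hex-1-ene F8 (E/Z mixture).
- Mild hydrolysis (oxalic acid, wet THF) gives aldehyde 7.

Further compounds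
F1 | step 7 | methyl (2E,6S)-2,6-dimethyl-6-[(triethylsilyl)peroxy]-8-(2,6,6-trimethylcyclohex-1-en-1-yl)oct-2-enoate | COC(=O)/C(C)=C/CC[C@@](C)(CCC1=C(C)CCCC1(C)C)OO[Si](CC)(CC)CC
F2 | step 7 | methyl (2E,6S)-6-hydroperoxy-2,6-dimethyl-8-(2,6,6-trimethylcyclohex-1-en-1-yl)oct-2-enoate | COC(=O)/C(C)=C/CC[C@@](C)(CCC1=C(C)CCCC1(C)C)OO
F3 | step 6 | (4R)-4-{(3R)-3-methyl-3-[(triethylsilyl)peroxy]-5-(2,6,6-trimethylcyclohex-1-en-1-yl)pentyl}oxetan-2-one | O=C1C[C@@H](CC[C@@](C)(CCC2=C(C)CCCC2(C)C)OO[Si](CC)(CC)CC)O1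
F4 | step 2 | (S)-2-methyl-2-[2-(2,6,6-trimethylcyclohex-1-en-1-yl)ethyl]oxetane | C[C@]1(CCC2=C(C)CCCC2(C)C)CCO1
F5 | step 2 | (R)-3-hydroperoxy-3-methyl-5-(2,6,6-trimethylcyclohex-1-en-1-yl)pentan-1-ol | OCC[C@@](C)(CCC1=C(C)CCCC1(C)C)OO
F6 | step 2 | triethyl{[(3R)-3-methyl-1-(triethylsilyloxy)-5-(2,6,6-trimethylcyclohex-1-en-1-yl)pentan-3-yl]peroxy}silane | CC[Si](CC)(CC)OCC[C@@](C)(CCC1=C(C)CCCC1(C)C)OO[Si](CC)(CC)CC
F7 | step 2 | (R)-3-methyl-3-[(triethylsilyl)peroxy]-5-(2,6,6-trimethylcyclohex-1-en-1-yl)pentanal | O=CC[C@@](C)(CCC1=C(C)CCCC1(C)C)OO[Si](CC)(CC)CC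
F8 | step 2 | (4R)-1-methoxy-4-methyl-4-[(triethylsilyl)peroxy]-6-(2,6,6-trimethylcyclohex-1-en-1-yl)hex-1-ene (E/Z mixture) | COC=CC[C@@](C)(CCC1=C(C)CCCC1(C)C)OO[Si](CC)(CC)CC
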